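(The readings stem from a simulated flask with constants of no real substance; the scatter is artificial.)

Between 4.00 min and 8.00 min of the blue run, J fell by 18 percentage points of its charge while E rose by 5 points, so I asked what share of the J consumed still stood as E.

| flask | J | D | Q | temperature | remark | time |
|---|---|---|---|---|---|---|
| blue | 0.012 M | 0.030 M | 0.012 M | 100 °C | the very flask that is asked about, followed so far |  |
| red | 0.012 M | 0.015 M | 0.012 M | 95 °C | run made earlier |  |
| flask | 0.012 M | 0.0300 M | 0.0120 M | 100 °C |  | 12 min |

blue run (percent of the J charged)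

| time / min | E / % | J / % |
|---|---|---|
| 0.500 | 8 | 96 |
| 1.33 | 12 | 89 |
| 2.50 | 17 | 76 |
| 4.00 | 25 | 66 |
| 6.00 | 28 | 58 |
| 8.00 | 30 | 48 |

red run (percent of the J charged)

| time / s | E / % | J / % |
|---|---|---|
| 10.0 | 0 | 100 |
| 15.0 | 0 | 102 |
| 25.0 | 3 | 97 |
| 40.0 | 3 | 96 |
| 60.0 | 5 | 93 |
| 120 | 8 | 91 |

(scatter of a reading: 2 percentage points)

- beta: change nothing and wait 6.0 min more
- alpha: at 12 min raise the temperature by 20 K, then wait 6.0 min
- theta: at 12 min take out 90 % of the E then present, then wait 6.0 min
- epsilon: at 12 min add D, 50.0 % of the amount charged, then wait 6.0 min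

* E, in percent of the J first charged, at 12 min
* which option adds most E ("none" when 2 percentage points or less is all one gets) (beta / alpha / theta / epsilon / none)
* E present, with what was taken out counted in, in percent of the J first charged, after beta
* E present, with what was taken out counted in, in percent of the J first charged, after alpha

- removed E is counted in
- additions bring no volume worth counting

In its first instants the blue flask showed no gap beyond the scatter: at 1.33 min J had lost 11 points and E stood at 12.0 %. In the middle the share kept, the selectivity E/x with x the fraction of J consumed, was 0.735 at 4.00 min and 0.577 at 8.00 min. I joined the two ends with a straight line from a share of one at the start, which gives E = x(1 − x/g), with g the reach, the consumed fraction at which that line would meet zero. The two readings, each with its scatter, gave 1.28 and 1.23, so I took 1.26.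

On this curve E tops out at 0.315, where x is 0.630. Reading J as first order from its 8.00 min value gave 0.0917 min⁻¹, so at 12 min I had x = 0.667, just past the top, and E = 0.314. Waiting gave me x = 0.808 and E = 0.290. For alpha I assumed a clock 3 times faster on the same curve, which gave 0.936 and E = 0.241. Taking E out, I judged, returns the flask to the early end of the curve, so I chose theta.

The forecast gave 31 %, 26 % after beta and 14 % after alpha, chose theta, and held E “already past the peak, so waiting loses E”; my curve pointed the same way, but my figures after beta and alpha stood higher.

The flask gave 29.4 % at 12 min, 26.3 % after beta and 23.5 % after alpha, and theta was best, adding 9.4 points.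

    J + D ⇌ Q + E (K = 0.730, k = 0.0585 M⁻¹ s⁻¹, Ea = 65.0 kJ mol⁻¹, ΔH = 12.0 kJ mol⁻¹)
    J + E → L (k = 0.135 M⁻¹ s⁻¹, Ea = 56.0 kJ mol⁻¹)
    E + D ⇌ Q + X (K = 3.40, k = 0.00194 M⁻¹ s⁻¹, Ea = 59.0 kJ mol⁻¹, ΔH = −53.0 kJ mol⁻¹)
    (constants at 100 °C)

With the flask's J of 38.8 % at 12.0 min, the curve gives 31.4 % against the 29.4 % found. The neighbour flask kept at 85 °C held J at 61.8 %, and the same g gives 26.6 % against its 25.0 %. The flask had not come to rest at 12 min, however. At 120 min its J stands at 7.31 %, the curve gives 24.3 %, and E has fallen to 6.50 %.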